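**Strategy.** Everything rests on cutting the C2–C3 bond of the octan-1-one chain: the CH2 next to the aryl ketone is joined to the acyclic tertiary carbinol carbon C3 (CH3, OH, C4 chain). The key step is a lithiation–borylation: the α-lithiated triisopropylbenzoate of a sulcatol-derived secondary alcohol adds to a 2-arylallyl boronic ester, the allylic CH2 migrates from boron to carbon with loss of benzoate (1,2-metallate shift), and peroxide converts C–B into C–OH. One operation thus forms C2–C3 and sets the C3 stereocentre stereospecifically from a secondary carbinol. The precursor's 1,1-disubstituted alkene is the masked ketone (ozonolysis); the bromohydroquinone travels as its bis-MOM ether.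

Key step: step 8

Remark (assumption): (R)-6-methylhept-5-en-2-ol ((R)-sulcatol) of high enantiomeric purity is taken as a commercial material. Its configuration is inverted in step 5, and the target carbinol centre is (S).

**Route**

Step 1
Reactants: 1 2,5-dibromobenzene-1,4-diol
Product: 2 1,4-dibromo-2,5-bis(methoxymethoxy)benzene
Conditions: MOMCl (2.5 equiv), iPr2NEt, CH2Cl2, 0 °C to rt
Reagents that add atoms: chloromethyl methyl ether (MOMCl), COCCl
Why: O-alkylation of both phenols gives the bis-acetal, a protecting group that should survive organomagnesium and boronate chemistry, basic peroxide and ozone and be removable with mild acid.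

Step 2
Reactants: 2 1,4-dibromo-2,5-bis(methoxymethoxy)benzene; 3 prop-2-yn-1-ol
Product: 6 2-[4-bromo-2,5-bis(methoxymethoxy)phenyl]prop-2-en-1-ol, via aryl Grignard reagent 4 (not isolated), via alkenylmagnesium alkoxide 5 (not isolated)
Conditions: iPrMgCl·LiCl (1.05 equiv), THF, 0 °C to rt; then 3 (0.7 equiv, first deprotonated with iPrMgCl), CuI (10 mol%), THF, 0 °C to rt; aq. NH4Cl
Reagents that add atoms: none
Why: Bromine–magnesium exchange on the symmetrical dibromide should give a single mono-Grignard reagent, which adds across the alkyne of the magnesium propargyl alkoxide in the copper-catalysed, alkoxide-directed anti-carbomagnesiation, placing the aryl group on the internal carbon; protonation gives the 2-arylallyl alcohol.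

Step 3
Reactants: 6 2-[4-bromo-2,5-bis(methoxymethoxy)phenyl]prop-2-en-1-ol
Product: 7 2-[4-bromo-2,5-bis(methoxymethoxy)phenyl]allyl methyl carbonate
Conditions: ClCO2Me, pyridine, CH2Cl2, 0 °C
Reagents that add atoms: methyl chloroformate, COC(=O)Cl
Why: Acylation of the primary allylic alcohol installs the carbonate leaving group needed for copper-catalysed allylic borylation.

Step 4
Reactants: 7 2-[4-bromo-2,5-bis(methoxymethoxy)phenyl]allyl methyl carbonate
Product: 8 2-{2-[4-bromo-2,5-bis(methoxymethoxy)phenyl]prop-2-en-1-yl}-5,5-dimethyl-1,3,2-dioxaborinane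
Conditions: B2neop2 (1.2 equiv), CuCl (5 mol%), Xantphos (5 mol%), KOtBu (10 mol%), THF, 0 °C to rt
Reagents that add atoms: bis(neopentyl glycolato)diboron, CC1(C)COB(OC1)B1OCC(C)(C)CO1
Why: Copper(I)-catalysed allylic borylation (SN2′ substitution of the carbonate by a boryl-copper species) should give a single allylboronate because the 2-arylallyl unit has two equivalent CH2 termini, while the aryl bromide is inert to boryl-copper at this temperature.

Step 5
Reactants: 9 (R)-6-methylhept-5-en-2-ol
Product: 10 (S)-6-methylhept-5-en-2-yl 2,4,6-triisopropylbenzoate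
Conditions: 2,4,6-triisopropylbenzoic acid, PPh3, DIAD, THF, 0 °C to rt
Reagents that add atoms: 2,4,6-triisopropylbenzoic acid, CC(C)c1cc(C(C)C)c(C(=O)O)c(C(C)C)c1
Why: Mitsunobu esterification proceeds by SN2 displacement of the alkoxyphosphonium ion by the carboxylate, inverting the (R)-carbinol to the (S)-benzoate that the key step requires.

Step 6
Reactants: 10 (S)-6-methylhept-5-en-2-yl 2,4,6-triisopropylbenzoate
Product: 11 (S)-6-hydroxy-6-methylheptan-2-yl 2,4,6-triisopropylbenzoate
Conditions: Co(acac)2 (cat.), PhSiH3, O2 (1 atm), THF, rt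
Reagents that add atoms: dioxygen, O=O
Why: Mukaiyama hydration (cobalt-hydride hydrogen-atom transfer to the trisubstituted alkene, trapping of the tertiary radical by O2, reduction by silane) should give the Markovnikov tertiary alcohol without touching the hindered ester or the remote stereocentre.

Step 7
Reactants: 11 (S)-6-hydroxy-6-methylheptan-2-yl 2,4,6-triisopropylbenzoate
Product: 12 (S)-6-methyl-6-(triethylsilyloxy)heptan-2-yl 2,4,6-triisopropylbenzoate
Conditions: TESOTf, 2,6-lutidine, CH2Cl2, −78 to 0 °C
Reagents that add atoms: triethylsilyl trifluoromethanesulfonate, CC[Si](CC)(CC)OS(=O)(=O)C(F)(F)F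
Why: Silylation of the tertiary alcohol with the silyl triflate removes the only acidic proton before the organolithium step; the TES ether should survive sBuLi/TMEDA at −60 °C and basic peroxide and fall off in the final acid treatment.

Step 8
Reactants: 12 (S)-6-methyl-6-(triethylsilyloxy)heptan-2-yl 2,4,6-triisopropylbenzoate; 8 2-{2-[4-bromo-2,5-bis(methoxymethoxy)phenyl]prop-2-en-1-yl}-5,5-dimethyl-1,3,2-dioxaborinane
Product: 16 (S)-2-[4-bromo-2,5-bis(methoxymethoxy)phenyl]-4,8-dimethyl-8-(triethylsilyloxy)non-1-en-4-ol, via lithiated benzoate 13 (not isolated), via boronate complex 14 (not isolated), via tertiary boronic ester 15 (not isolated)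
Conditions: sBuLi (1.2 equiv), TMEDA (6 equiv), CPME, −60 °C, 2 h; then 8 (1.5 equiv), −60 °C to rt (50 °C if needed); then 2 M NaOH, 30% H2O2, THF, 0 °C to rt
Reagents that add atoms: hydrogen peroxide, OO
Why: sBuLi/TMEDA removes the α-hydrogen of the hindered benzoate 12 with retention to give the dipole-stabilised, configurationally stable organolithium 13, which adds to boron of 8 with retention to form boronate complex 14; on warming, the allylic CH2 migrates from boron to carbon anti to the departing triisopropylbenzoate (inversion at carbon), creating the C2–C3 bond in 15, and NaOH/H2O2 oxidises C–B to C–OH with retention. The closest known reaction type is the lithiation–borylation of secondary dialkyl 2,4,6-triisopropylbenzoates with neopentyl glycol boronic esters (a Matteson-type 1,2-metallate rearrangement). No ring is closed. The new tetrasubstituted stereocentre is controlled only by the (S)-configuration of 12: OH ends where H was and the CH2 group opposite the former C–O bond, which corresponds to the (S)-carbinol of the target. The step needs the organolithiums to choose boron over the aryl bromide and the styrenic alkene, which is secured by completing the deprotonation before 8 is added and by using 8 in excess over total alkyllithium at −60 °C so that no free organolithium persists. Regiochemistry of allyl transfer is not an issue because the 2-arylallyl group has two equivalent CH2 termini.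

Step 9
Reactants: 16 (S)-2-[4-bromo-2,5-bis(methoxymethoxy)phenyl]-4,8-dimethyl-8-(triethylsilyloxy)non-1-en-4-ol
Product: 17 (S)-1-[4-bromo-2,5-bis(methoxymethoxy)phenyl]-3-hydroxy-3,7-dimethyl-7-(triethylsilyloxy)octan-1-one
Conditions: O3, CH2Cl2/MeOH, −78 °C (indicator dye); then Me2S, −78 °C to rt
Reagents that add atoms: ozone, [O-][O+]=O
Why: Ozonolysis of the only C=C (an electron-rich 1,1-disubstituted styrene, far more reactive than the bromodialkoxyarene) with reductive work-up should unveil the aryl ketone under neutral conditions that neither dehydrate nor retro-aldolise the tertiary aldol, and the carbinol centre carries no acidic hydrogen.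

Step 10
Reactants: 17 (S)-1-[4-bromo-2,5-bis(methoxymethoxy)phenyl]-3-hydroxy-3,7-dimethyl-7-(triethylsilyloxy)octan-1-one
Product: 18 (S)-1-(4-bromo-2,5-dihydroxyphenyl)-3,7-dihydroxy-3,7-dimethyloctan-1-one
Conditions: 2 M aq. HCl, MeOH/THF, 0 °C to rt
Reagents that add atoms: none
Why: Acid-catalysed acetal hydrolysis should remove both aryl MOM ethers and the TES ether in one operation at room temperature, conditions chosen to be too mild to dehydrate the tertiary β-hydroxy ketone, leaving the (S)-carbinol intact.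

**Compound list**

1 | 2,5-dibromobenzene-1,4-diol | Oc1cc(Br)c(O)cc1Br | starting material
2 | 1,4-dibromo-2,5-bis(methoxymethoxy)benzene | COCOc1cc(Br)c(OCOC)cc1Br | intermediate
3 | prop-2-yn-1-ol | C#CCO | starting material
4 | [4-bromo-2,5-bis(methoxymethoxy)phenyl]magnesium chloride (LiCl complex) | COCOc1cc(Br)c(OCOC)cc1[Mg]Cl | intermediate
5 | 4-[4-bromo-2,5-bis(methoxymethoxy)phenyl]-2,5-dihydro-1,2-oxamagnesole (cyclic alkenylmagnesium alkoxide, Mg cis to CH2O) | [Mg]1OCC(=C1)c1cc(OCOC)c(Br)cc1OCOC | intermediate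
6 | 2-[4-bromo-2,5-bis(methoxymethoxy)phenyl]prop-2-en-1-ol | C=C(CO)c1cc(OCOC)c(Br)cc1OCOC | intermediate
7 | 2-[4-bromo-2,5-bis(methoxymethoxy)phenyl]allyl methyl carbonate | C=C(COC(=O)OC)c1cc(OCOC)c(Br)cc1OCOC | intermediate
8 | 2-{2-[4-bromo-2,5-bis(methoxymethoxy)phenyl]prop-2-en-1-yl}-5,5-dimethyl-1,3,2-dioxaborinane | C=C(CB1OCC(C)(C)CO1)c1cc(OCOC)c(Br)cc1OCOC | intermediate
9 | (R)-6-methylhept-5-en-2-ol ((R)-sulcatol) | C[C@@H](O)CCC=C(C)C | starting material
10 | (S)-6-methylhept-5-en-2-yl 2,4,6-triisopropylbenzoate | C[C@H](OC(=O)c1c(C(C)C)cc(C(C)C)cc1C(C)C)CCC=C(C)C | intermediate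
11 | (S)-6-hydroxy-6-methylheptan-2-yl 2,4,6-triisopropylbenzoate | C[C@H](OC(=O)c1c(C(C)C)cc(C(C)C)cc1C(C)C)CCCC(C)(C)O | intermediate
12 | (S)-6-methyl-6-(triethylsilyloxy)heptan-2-yl 2,4,6-triisopropylbenzoate | C[C@H](OC(=O)c1c(C(C)C)cc(C(C)C)cc1C(C)C)CCCC(C)(C)O[Si](CC)(CC)CC | intermediate
13 | (S)-2-lithio-6-methyl-6-(triethylsilyloxy)heptan-2-yl 2,4,6-triisopropylbenzoate (Li in place of the former H) | C[C@]([Li])(OC(=O)c1c(C(C)C)cc(C(C)C)cc1C(C)C)CCCC(C)(C)O[Si](CC)(CC)CC | intermediate
14 | lithium boronate complex of 13 and 8 ((S) at the carbinol carbon, B in place of Li) | [Li+].C[C@](OC(=O)c1c(C(C)C)cc(C(C)C)cc1C(C)C)(CCCC(C)(C)O[Si](CC)(CC)CC)[B-]1(CC(=C)c2cc(OCOC)c(Br)cc2OCOC)OCC(C)(C)CO1 | intermediate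
15 | 2-{(R)-2-[4-bromo-2,5-bis(methoxymethoxy)phenyl]-4,8-dimethyl-8-(triethylsilyloxy)non-1-en-4-yl}-5,5-dimethyl-1,3,2-dioxaborinane | C[C@@](CC(=C)c1cc(OCOC)c(Br)cc1OCOC)(CCCC(C)(C)O[Si](CC)(CC)CC)B1OCC(C)(C)CO1 | intermediate
16 | (S)-2-[4-bromo-2,5-bis(methoxymethoxy)phenyl]-4,8-dimethyl-8-(triethylsilyloxy)non-1-en-4-ol | CC(C)(O[Si](CC)(CC)CC)CCC[C@](C)(O)CC(=C)c1cc(OCOC)c(Br)cc1OCOC | intermediate
17 | (S)-1-[4-bromo-2,5-bis(methoxymethoxy)phenyl]-3-hydroxy-3,7-dimethyl-7-(triethylsilyloxy)octan-1-one | CC(C)(O[Si](CC)(CC)CC)CCC[C@](C)(O)CC(=O)c1cc(OCOC)c(Br)cc1OCOC | intermediate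
18 | (S)-1-(4-bromo-2,5-dihydroxyphenyl)-3,7-dihydroxy-3,7-dimethyloctan-1-one | CC(C)(O)CCC[C@](C)(O)CC(=O)c1cc(O)c(Br)cc1O | target

**Totals.** Total step count: 10. Longest linear sequence: 7 steps (steps 1–4, then 8–10).

**Steps most likely to fail**

1. Step 8. Residual sBuLi or the lithiated benzoate may undergo bromine–lithium exchange at the aryl bromide or add to the styrenic alkene before the boronate complex forms. Deprotonation of the dialkyl benzoate may also be incomplete, or the 1,2-shift of the hindered complex may be slow. Fallback (sets out from 12 and from the aryl Grignard reagent 4; returns at 17): the aryl bromide is kept away from the organolithium. Lithiated benzoate 13 is captured with 2-allyl-5,5-dimethyl-1,3,2-dioxaborinane to give the lithium allylboronate complex F1, which should rearrange on warming to the tertiary boronic ester F2 and be oxidised (NaOH/H2O2) to (S)-4,8-dimethyl-8-(triethylsilyloxy)non-1-en-4-ol F3. Ozonolysis (O3, then Me2S) should give (S)-3-hydroxy-3,7-dimethyl-7-(triethylsilyloxy)octanal F4. Addition of 4 (2.2 equiv, THF, −40 °C) should give (3S)-1-[4-bromo-2,5-bis(methoxymethoxy)phenyl]-3,7-dimethyl-7-(triethylsilyloxy)octane-1,3-diol F5 as a mixture of C1 epimers. Oxidation of the benzylic secondary alcohol (MnO2 or Dess–Martin periodinane) then gives 17.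

2. Step 2. The aryl Grignard reagent may deprotonate the terminal alkyne instead of adding across it, may couple with the 2-bromopropane formed in the exchange under copper catalysis, or may turn over slowly because of chelation by the ortho MOM group. Fallback (sets out from 2; returns at 6): mono bromine–lithium exchange (nBuLi, THF, −78 °C) gives [4-bromo-2,5-bis(methoxymethoxy)phenyl]lithium F6. Acylation with 2-(tert-butyldimethylsilyloxy)-N-methoxy-N-methylacetamide should give 1-[4-bromo-2,5-bis(methoxymethoxy)phenyl]-2-(tert-butyldimethylsilyloxy)ethan-1-one F7. Wittig methylenation (Ph3P=CH2, THF, 0 °C) should give {2-[4-bromo-2,5-bis(methoxymethoxy)phenyl]allyloxy}(tert-butyl)dimethylsilane F8, and TBAF (THF, 0 °C) releases 6.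

3. Step 10. Protic acid may dehydrate the tertiary β-hydroxy ketone (followed by oxa-Michael closure of the ortho phenol to a chromanone) or ionise a tertiary alcohol before the second MOM group is gone. Fallback (sets out from 17; returns at 18): a non-protic end game. TMSOTf/2,2′-bipyridyl (MeCN, 0 °C) should convert both aryl MOM ethers into trimethylsilyl ethers and silylate the C3 hydroxyl, giving (S)-1-[4-bromo-2,5-bis(trimethylsilyloxy)phenyl]-3,7-dimethyl-7-(triethylsilyloxy)-3-(trimethylsilyloxy)octan-1-one F9. Buffered fluoride (TBAF/AcOH, THF, 0 °C) then removes all four silyl groups to give 18.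

**Further compounds**

F1 | step 8 | lithium boronate complex of 13 and 2-allyl-5,5-dimethyl-1,3,2-dioxaborinane | [Li+].C[C@](OC(=O)c1c(C(C)C)cc(C(C)C)cc1C(C)C)(CCCC(C)(C)O[Si](CC)(CC)CC)[B-]1(CC=C)OCC(C)(C)CO1
F2 | step 8 | 2-[(R)-4,8-dimethyl-8-(triethylsilyloxy)non-1-en-4-yl]-5,5-dimethyl-1,3,2-dioxaborinane | C[C@@](CC=C)(CCCC(C)(C)O[Si](CC)(CC)CC)B1OCC(C)(C)CO1
F3 | step 8 | (S)-4,8-dimethyl-8-(triethylsilyloxy)non-1-en-4-ol | CC(C)(O[Si](CC)(CC)CC)CCC[C@](C)(O)CC=C
F4 | step 8 | (S)-3-hydroxy-3,7-dimethyl-7-(triethylsilyloxy)octanal | CC(C)(O[Si](CC)(CC)CC)CCC[C@](C)(O)CC=O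
F5 | step 8 | (3S)-1-[4-bromo-2,5-bis(methoxymethoxy)phenyl]-3,7-dimethyl-7-(triethylsilyloxy)octane-1,3-diol (both C1 epimers) | CC(C)(O[Si](CC)(CC)CC)CCC[C@](C)(O)CC(O)c1cc(OCOC)c(Br)cc1OCOC
F6 | step 2 | [4-bromo-2,5-bis(methoxymethoxy)phenyl]lithium | COCOc1cc(Br)c(OCOC)cc1[Li]
F7 | step 2 | 1-[4-bromo-2,5-bis(methoxymethoxy)phenyl]-2-(tert-butyldimethylsilyloxy)ethan-1-one | CC(C)(C)[Si](C)(C)OCC(=O)c1cc(OCOC)c(Br)cc1OCOC
F8 | step 2 | {2-[4-bromo-2,5-bis(methoxymethoxy)phenyl]allyloxy}(tert-butyl)dimethylsilane | C=C(CO[Si](C)(C)C(C)(C)C)c1cc(OCOC)c(Br)cc1OCOC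
F9 | step 10 | (S)-1-[4-bromo-2,5-bis(trimethylsilyloxy)phenyl]-3,7-dimethyl-7-(triethylsilyloxy)-3-(trimethylsilyloxy)octan-1-one | CC(C)(O[Si](CC)(CC)CC)CCC[C@](C)(O[Si](C)(C)C)CC(=O)c1cc(O[Si](C)(C)C)c(Br)cc1O[Si](C)(C)C
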